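**Feed constant.** 0.688 min⁻¹ is what I read as the feed constant: the fraction of the Q still present that turns into G each minute. It comes from G plus E at 0.200 min, which is 12.6% of the charge at 3.3 mM and 13.1% at 14 mM. These shares match within the scatter, so I take the feed as first order in Q, with the same constant at any of these charges.

| flask | Q | J | remark | time |
|---|---|---|---|---|
| north-east | 3.3 mM | 1.1 equiv | run made earlier |  |
| south-west | 14 mM | 1.1 equiv | run made earlier |  |
| maple | 3.0 mM | 1.10 equiv |  | 6.0 min |
| elm | 6.0 mM | 1.10 equiv |  | 6.0 min |
| birch | 12 mM | 1.10 equiv |  | 6.0 min |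

| run | time / min | G / % | E / % |
|---|---|---|---|
| north-east | 0.200 | 12.6 | 0 |
| north-east | 0.667 | 30.7 | 3.4 |
| north-east | 1.00 | 36.8 | 6.8 |
| north-east | 1.50 | 41.4 | 10.9 |
| north-east | 2.50 | 37.5 | 21.1 |
| north-east | 3.00 | 33.9 | 26.7 |
| south-west | 0.200 | 11.7 | 1.4 |
| south-west | 0.667 | 19.8 | 10.7 |
| south-west | 1.00 | 21.4 | 17.9 |
| south-west | 1.50 | 20.2 | 27.5 |
| south-west | 2.50 | 14.7 | 41.1 |
| south-west | 3.00 | 12.5 | 46.9 |

(scatter of a reading: 0.5 percentage points)

* amount of G at the end, in percent of the Q charged for maple, elm, birch, in this order
* the course of these numbers from the first flask to the last (rises all the way / hardly changes / rises, then falls / falls all the way / falls, then rises)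

- "hardly changes" means that all values lie within two and a half points (for a concentration: within two and a half percent of the largest)

**The slowing.** At the start, G is fed at 0.688 min⁻¹ times the charge. Q is the limiting reagent at 1.10 equiv of J, and the feed is this constant times the Q present, so it falls as Q falls, with a half-life of 1.01 min. By 6.0 min the feed has slowed by a factor of 61.9, which leaves 1.61% of the Q charged in each flask.

**My reckoning.** The end feed is 0.0111 min⁻¹ times the charge, so the G at the end is mostly G made earlier that has not yet been cleared. At 3.00 min, under the same feed, the run at 14 mM holds 12.5% of G and the run at 3.3 mM holds 33.9%. I therefore expect the row to fall with every increase in charge.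

**The forecast.** It gives 22%, 11% and 4%, and the course falls all the way, on its own ground: “G → E scales with concentration”. It parts from my reckoning on the feed: I let Q decay at the feed constant, while the forecast expects G plus E to reach a plateau near 65%.

**The flasks.** They give 18.9%, 9.93% and 4.99%, and the course falls all the way.

    J + G → E (k = 1.30 M⁻¹ s⁻¹)
    2 G → Z (k = 1.80 M⁻¹ s⁻¹)
    Q → G (k = 0.0110 s⁻¹)

**At the end.** Against my 1.61%, maple holds 1.91% of its Q at 6.00 min, and elm holds 1.9% at 6.00 min. In maple at 6.00 min, G is made at 0.230 of the rate at which it is used up, and the step to E uses G at 1.4 times the rate of the loss of 2 G to Z.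

The earlier runs and the new flask stem from a simulated flask for substances that don't exist; the scatter is artificial.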